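Over a run of 3.0 h, target slowly passes into over-reaction product, and the vessels differ in how old they let target become before the reading.

the same everywhere: substrate 48 mM; initiator 2.4 mM

|  | partner | time | remark |
|---|---|---|---|
| oak | 96.0 mM | 3.0 h | a tube with plug flow, the mixed feed as stated, residence time 3.0 h |
| cedar | 96.0 mM (fed, over 2.40 h) | 3.0 h | a stirred flask in which partner is dosed at a steady rate over 2.40 h without added volume, worked up at 3.0 h |
| ash | 96.0 mM | 3.0 h | a closed flask charged with all of it at once and left for 3.0 h |
| maple | 96.0 mM |  | one stirred flow tank at steady state, fed with the mixture as stated, mean residence time 3.0 h |

    initiator → 2 initiating radical (k1 = 9.8 × 10⁻⁴ /min)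
    substrate + initiating radical → chain carrier (k2 = 1.4 × 10⁵ /M/min)
    partner + chain carrier → target + initiating radical (k3 = 12000 /M/s)
    2 initiating radical → ended chains A (k4 = 1 × 10⁶ /M/s)
    2 chain carrier → ended chains B (k5 = 5 × 10⁷ /M/s)
    target → over-reaction product (k6 = 0.0051 /min)
    substrate ⇌ dormant form (K7 = 1.3, k7 = 0.013 /min)

- a species is counted by the substrate in it: one ended chains B counts as two
- a doubled species enters its step squared and goes two at a time
- the stated concentrations are those of everything mixed, before any reaction; amounts are the same in each set-up
- the feed brings no volume worth counting
- run time (oak): 3.0 h

- the set-up with the highest share of target in all that became target or over-reaction product, at the outlet or at the end ("none" if the first two lie within 2 percentage points) (oak / cedar / ash / maple / none)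
- share of target in all that became target or over-reaction product, at the outlet or at the end, oak
- share of target in all that became target or over-reaction product, at the outlet or at the end, cedar
- share of target in all that became target or over-reaction product, at the outlet or at the end, ash
- share of target in all that became target or over-reaction product, at the outlet or at the end, maple

The carried quantity is the life of target against over-reaction, the reciprocal of 0.0051 /min, here 196 min. A portion of target of age a keeps exp(−a/life), so a share read from a flask converts to an equivalent age, the life times the logarithm of the inverse share.

A small scale can be set up by rows, each row a pattern of birth times.

The zero row is the statistical case, the stirred tank, where ages are spread at random. Outflow and over-reaction both act first-order on c(target), so maple stands at 52.1%, however the chain runs.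

The next row has all target born at the start, giving 39.9%.

The next row is the chain's own clock. With c(initiating radical) near 1.98 × 10⁻⁴ mM, substrate falls pseudo-first-order at 0.0277 /min, a time of 36.1 min, shorter than the life. Ash and oak, the same kinetics in two vessels, therefore sit near 48.4%. Substrate enters the dormant form about half as fast, and what returns later lifts that row a little.

The last row is cedar. Partner is dosed over 2.40 h, and this row supposes target born evenly over that time, which is a supposition and not a finding about the chain. Such birth gives 59.0%, above the tank, so this reckoning puts cedar ahead.

The forecast gives 51.5% for oak, 59% for cedar, 51.5% for ash and 52.1% for maple, with cedar best, on the ground that “Dosing the partner holds the chain back and shifts target formation later”. For ash and oak it stands above the reckoning here.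

The flask gives 51.0% for oak, 60.4% for cedar, 51.0% for ash and 52.1% for maple, so cedar leads. Cedar and ash end with equal target, 43.0% and 42.9%, but cedar holds less over-reaction product, 28.2% against 41.2%. Through the life, cedar's share reads as an equivalent age of 1.65 h and ash's as 2.20 h. The same cedar flask read at 12 h shows 7.51%, an equivalent age of 8.46 h.

(All constants are assumed; the run is a simulation.)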